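**Assumptions (one line each)**
- 7-Octenal, nonyltriphenylphosphonium bromide, 9-BBN and 2-bromophenol are taken as commercial. Catalysts and terminal oxidants are named in the conditions and not numbered.
- The target configuration is (4S,5R,6R): C5–OH and C6–OH are cis, and C4–OH is trans to C5–OH. The (Z)-C17 chain is (Z)-heptadec-8-enyl.

## Retrosynthetic overview
1. Target ← trans-opening by water at the allylic C4 of the syn-epoxy-enone **9** (Fürst–Plattner, anti to the epoxide oxygen).
2. **9** ← hydroxyl-directed epoxidation of the γ,δ-alkene of the ortho-quinol **8**; the epoxide forms syn to the C6–OH.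
3. **8** ← enantioselective hydroxylative dearomatization of the 2-alkylphenol **7**. This sets C6 and is the only step that forms a stereocentre from an achiral substrate; the six-membered ring is the pre-existing benzene ring.
4. **7** ← B-alkyl Suzuki coupling of 2-bromophenol with the 9-BBN adduct of (Z)-heptadeca-1,8-diene, which comes from a Z-selective Wittig reaction of 7-octenal.

## Route

**Step 1**
Reactants: **1** 7-octenal; **2** nonyltriphenylphosphonium bromide
Product: **3** (8Z)-heptadeca-1,8-diene
Conditions: NaHMDS, THF, –78 → 0 °C, then add 1; 2 h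
Reagents that add atoms: none (the C9 unit comes from numbered reactant 2; NaHMDS adds nothing)
Why: Wittig olefination with a non-stabilised, salt-free ylide gives the Z-alkene (≥95:5) and leaves the terminal alkene untouched.

**Step 2**
Reactants: **3**; **4** 9-BBN
Product: **5** B-[(8Z)-heptadec-8-en-1-yl]-9-BBN
Conditions: 9-BBN (0.95 equiv, 0.5 M in THF), 0 °C → rt, 3 h
Reagents that add atoms: none (9-BBN is numbered reactant 4)
Why: Hydroboration by 9-BBN is anti-Markovnikov and strongly prefers the terminal alkene over the hindered Z-1,2-disubstituted alkene.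

**Step 3**
Reactants: **5**; **6** 2-bromophenol
Product: **7** 2-[(8Z)-heptadec-8-en-1-yl]phenol
Conditions: Pd(dppf)Cl2 (5 mol%), K3PO4 (3 equiv), THF/H2O (10:1), 65 °C, 12 h, in the same pot as step 2
Reagents that add atoms: none
Why: B-alkyl Suzuki–Miyaura coupling forms the sp3–sp2 bond and tolerates a free phenol and the Z-alkene (the extra base equivalent covers the phenol O–H).

**Step 4**
Reactants: **7**
Product: **8** (6R)-6-hydroxy-6-[(8Z)-heptadec-8-en-1-yl]cyclohexa-2,4-dien-1-one
Conditions: chiral C2-symmetric lactamide-derived 2-iodoresorcinol diether (Ishihara-type, 10 mol%), mCPBA (1.3 equiv), MeCN/H2O (10:1), 0.02 M, –10 °C, 2 h; cold work-up and use immediately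
Reagents that add atoms: water, O
Why: Proposed new method: enantioselective hydroxylative dearomatization of a simple monocyclic 2-alkylphenol to an ortho-quinol by an iodoarene(III) catalyst generated in situ by mCPBA. The phenol exchanges onto the chiral aryl-λ3-iodane, and the iodane's OH/H2O ligand is delivered to the alkyl-bearing ortho carbon through a five-membered arrangement. That delivery is ortho-selective, and the catalyst's chiral pocket fixes the enantioface at the new C6 quaternary carbinol. The closest known reactions are iodoarene-catalysed asymmetric dearomatization of naphthols and oxidative spirolactonization, and racemic PIDA/H2O or NaIO4 o-quinol formation. The chain alkene survives because mCPBA epoxidizes isolated cis-alkenes slowly at –10 °C and 0.02 M.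

**Step 5**
Reactants: **8** (crude, telescoped at ≤0.05 M)
Product: **9** 2-hydroxy-2-[(8Z)-heptadec-8-en-1-yl]-7-oxabicyclo[4.1.0]hept-4-en-3-one (C4–C5 epoxide cis to the C6–OH)
Conditions: VO(acac)2 (5 mol%), TBHP (1.3 equiv, 5.5 M in nonane), CH2Cl2, 0 °C, 3 h
Reagents that add atoms: tert-butyl hydroperoxide, CC(C)(C)OO (supplies the epoxide O)
Why: Sharpless-type vanadium epoxidation is directed by the tertiary allylic OH, so it delivers oxygen to the C4=C5 face syn to the C6–OH; the electron-poor enone C2=C3 and the isolated chain alkene are not epoxidized under these conditions.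

**Step 6**
Reactants: **9**
Product: **10** Pleiogenone A, (4S,5R,6R)-4,5,6-trihydroxy-6-[(8Z)-heptadec-8-en-1-yl]cyclohex-2-en-1-one
Conditions: HClO4 (2 mol%), THF/H2O (5:1), 0 °C → rt, 4 h
Reagents that add atoms: water, O
Why: Acid-catalysed vinyl-epoxide hydrolysis gives SN2-type trans-diaxial attack of water at the allylic C4 (the enone-destabilised cation disfavors SN1, and C5 is shielded by the quaternary C6), which inverts C4 to OH-up while C5–OH stays cis to C6–OH.

## Compound list
1 | 7-octenal | O=CCCCCCC=C | starting material
2 | nonyltriphenylphosphonium bromide | CCCCCCCCC[P+](c1ccccc1)(c1ccccc1)c1ccccc1.[Br-] | starting material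
3 | (8Z)-heptadeca-1,8-diene | C=CCCCCC/C=C\CCCCCCCC | intermediate
4 | 9-BBN | B1C2CCCC1CCC2 | starting material
5 | B-[(8Z)-heptadec-8-en-1-yl]-9-BBN | B1(CCCCCCC/C=C\CCCCCCCC)C2CCCC1CCC2 | intermediate
6 | 2-bromophenol | Oc1ccccc1Br | starting material
7 | 2-[(8Z)-heptadec-8-en-1-yl]phenol | Oc1ccccc1CCCCCCC/C=C\CCCCCCCC | intermediate
8 | (6R)-6-hydroxy-6-[(8Z)-heptadec-8-en-1-yl]cyclohexa-2,4-dien-1-one | CCCCCCCC/C=C\CCCCCCC[C@]1(O)C(=O)C=CC=C1 | intermediate
9 | syn-epoxy-enone (epoxide cis to C6–OH) | CCCCCCCC/C=C\CCCCCCC[C@]1(O)C(=O)C=C[C@H]2O[C@@H]12 | intermediate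
10 | Pleiogenone A | CCCCCCCC/C=C\CCCCCCC[C@]1(O)C(=O)C=C[C@H](O)[C@H]1O | target

**Total steps:** 6. **Longest linear sequence:** 6 (7-octenal → 3 → 5 → 7 → 8 → 9 → 10).

## Three steps most likely to fail
1. **Step 4 (proposed new step).** The enantioselectivity and ortho-selectivity of dearomatizing a simple phenol are unproven. Para attack (quinone formation) and dimerization of 8 also compete.
   - Fallback, using known chemistry: racemic PIDA/H2O (Adler–Becker-type) dearomatization, then epoxidation to racemic 9 (or via the diene-diol route below), then chiral-phase HPLC resolution of 9 and continuation with step 6.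
2. **Step 5.** The free dienone 8 may dimerize (Diels–Alder) before it is epoxidized, and VO(acac)2/TBHP may be slow on an electron-poor diene.
   - Fallback: reduce 8 in situ by Luche reduction to the stable cyclohexa-2,4-diene-1,6-diol; epoxidize with VO(acac)2/TBHP, which is directed by both OH groups; oxidize the C1 allylic alcohol selectively with MnO2 to give 9.
3. **Step 6.** Water may attack by SN1 (giving cis/trans mixtures), conjugate addition at C3 may compete, or acid may trigger an α-ketol rearrangement.
   - Fallback: skip the epoxide. Dihydroxylate the C4=C5 bond of the diene-diol with OsO4/TMEDA (Donohoe), which delivers syn to the C6–OH. Invert C4 by Mitsunobu reaction with p-nitrobenzoic acid (C4–OH is the least hindered secondary OH), hydrolyse the ester, and re-oxidize C1 with MnO2.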